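**Plan**

- Retrosynthesis: the C3 carbonyl comes off first (allylic oxidation). The cuts then follow in this order: C2–C3 (zinc Barbier, cyclopentane), C9–C10 (B-alkyl Suzuki–Miyaura, cycloheptene), C1–C5 (enal Michael addition), C14–C15'/C2–C4' (Diels–Alder spiro-annulation) and C6–C7/O–C12 of the unprimed lactone (indium Barbier).
- Enabling feature: each half is numbered as a guaian-12,6-olide, primed for the half with spiro C4'. The tetrasubstituted C1=C10 alkene is shared by the central cyclohexene (C1, C2, C4', C15', C14, C10) and the unprimed cycloheptene. With the C2 carbonyl it is the enol double bond of a cyclohexane-1,3-dione, so C10 can be an alkenyl triflate and C9 a B-alkyl group grown from a C7 vinyl group.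
- Forward: dehydrocostus lactone is epimerised at C7 (butenolide, then retro-ene hydrogen return) and oxidised to the primed enone. A bis(silyloxy)diene builds the spiro dione, and the cis vinyl-lactone enal is added at C1. Triflation, methylenation, reduction and silylation give the coupling precursor. The cycloheptene closes, then the cyclopentane, then C3 is oxidised.
- Stereochemistry: C1', C5', C6' come from dehydrocostus lactone; C7' from hydrogen delivery syn to H6'; C4' from cycloaddition anti to C6'. C6/C7 come from (R)-glyceraldehyde acetonide and a syn-selective allylindium addition; C5 from the (R)-diphenylprolinol silyl ether catalyst; C2 from the tethered Barbier addition.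

Key step: step 20

Assumption: as drawn, both γ-lactones of the target are cis-fused (H6/H7 and H6'/H7' syn), so each half is 7-epi relative to dehydrocostus lactone while C1', C5', C6' keep the natural configuration.

Step 1
Reactants: 1 dehydrocostus lactone
Product: 2 13-(phenylsulfanyl)-11,13-dihydrodehydrocostus lactone
Conditions: PhSH (1.05 equiv), Et3N (0.1 equiv), CH2Cl2, 0 °C → rt
Reagents that add atoms: thiophenol, Sc1ccccc1
Why: Thia-Michael addition, in which the thiolate adds only to the conjugated lactone methylene and leaves the isolated 1,1-disubstituted alkenes alone; the new C11 centre is not retained.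

Step 2
Reactants: 2 13-(phenylsulfanyl)-11,13-dihydrodehydrocostus lactone
Product: 4 α-(phenylsulfanylmethylidene) lactone (C11=C13H–SPh), via chloro sulfide 3 (not isolated)
Conditions: NCS (1.05 equiv), CCl4, 0 °C → rt; then Et3N (1.5 equiv), 0 °C → rt
Reagents that add atoms: none
Why: Pummerer-type α-chlorination of the sulfide through its chlorosulfonium salt, then E1cB loss of HCl through the acidic C11–H, should give the push–pull vinyl sulfide; no stereocentre is formed.

Step 3
Reactants: 4 α-(phenylsulfanylmethylidene) lactone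
Product: 6 13-(phenylsulfonyl)-7(11)-butenolide (allyl sulfone), via vinyl sulfone 5 (not isolated)
Conditions: KHSO5 (as 2KHSO5·KHSO4·K2SO4, 3 equiv), MeOH/THF/H2O, 0 °C → rt; then Et3N (0.3 equiv), CH2Cl2, rt
Reagents that add atoms: potassium peroxymonosulfate, [K+].[O-]S(=O)(=O)OO
Why: Peroxymonosulfate oxidises sulfide to sulfone without epoxidising isolated alkenes, and base-catalysed vinyl-to-allyl sulfone isomerisation through the sulfonyl-stabilised allyl anion moves the alkene to C7=C11, which erases the C7 stereocentre; a weak amine base is used to spare the γ-hydrogen at C6.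

Step 4
Reactants: 6 13-(phenylsulfonyl)-7(11)-butenolide
Product: 7 13-oxo-7(11)-butenolide (3-formylbutenolide)
Conditions: LiN(SiMe3)2 (1.05 equiv), THF, −78 °C; Me3SiOOSiMe3 (1.2 equiv), −78 → 0 °C
Reagents that add atoms: bis(trimethylsilyl) peroxide, C[Si](C)(C)OO[Si](C)(C)C
Why: Oxidative desulfonylation, in which the α-sulfonyl carbanion (the less hindered and kinetically preferred site) is oxygenated by the silyl peroxide and the α-silyloxy sulfone collapses to the aldehyde with loss of sulfinate.

Step 5
Reactants: 7 13-oxo-7(11)-butenolide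
Product: 11 7-epi-dehydrocostus lactone, via tosylhydrazone 8 (not isolated), via allyl tosylhydrazine 9 (not isolated), via allyl diazene 10 (not isolated)
Conditions: TsNHNH2 (1.05 equiv), CHCl3, rt; catecholborane (2.5 equiv), 0 °C; NaOAc·3H2O (3 equiv), 60 °C
Reagents that add atoms: none
Why: Reductive 1,3-transposition of an enal tosylhydrazone (1,2-reduction, loss of sulfinate, retro-ene loss of N2 from the allylic diazene) returns the alkene to C11=C13 and delivers hydrogen to C7 within the molecule on the open face syn to H6 and anti to C5, which should set the cis-lactone.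

Step 6
Reactants: 11 7-epi-dehydrocostus lactone
Product: 12 3α-hydroxy-7-epi-dehydrocostus lactone
Conditions: SeO2 (0.3 equiv), t-BuOOH (2 equiv), CH2Cl2, 0 °C → rt
Reagents that add atoms: tert-butyl hydroperoxide, CC(C)(C)OO (oxygen relayed through selenium dioxide, O=[Se]=O)
Why: Riley allylic oxidation (ene reaction, then [2,3]-shift) prefers the ring CH2 next to the exocyclic methylene of the cyclopentane (CH2 before CH); the carbinol configuration (expected α, convex face) is removed in step 7.

Step 7
Reactants: 12 3α-hydroxy-7-epi-dehydrocostus lactone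
Product: 13 7-epi-dehydrozaluzanin C (primed enone)
Conditions: Dess–Martin periodinane (1.3 equiv), CH2Cl2, 0 °C → rt
Reagents that add atoms: none
Why: Dess–Martin oxidation of the secondary allylic alcohol should give the exocyclic α-methylene cyclopentanone without touching the alkenes or the lactone.

Step 8
Reactants: 14 methyl 3-(trimethylsilyloxy)but-2-enoate
Product: 15 1-methoxy-1,3-bis(trimethylsilyloxy)buta-1,3-diene
Conditions: LDA (1.1 equiv), THF, −78 °C; Me3SiCl (1.2 equiv), −78 °C → rt
Reagents that add atoms: chlorotrimethylsilane, C[Si](C)(C)Cl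
Why: Deprotonation of the ester enolisable through the γ-methyl group and O-silylation of the resulting dienolate is the standard preparation of 1,3-bis(silyloxy)dienes.

Step 9
Reactants: 13 7-epi-dehydrozaluzanin C; 15 1-methoxy-1,3-bis(trimethylsilyloxy)buta-1,3-diene
Product: 17 spiro triketone (cyclohexane-1,3-dione spiro-fused at C4'), via silyl cycloadduct 16 (not isolated)
Conditions: 15 (1.2 equiv), toluene, rt → 60 °C; then 1 M HCl, THF, 0 °C
Reagents that add atoms: none
Why: Diels–Alder reaction of the ketene-acetal diene with the s-cis exocyclic enone (a better dienophile than the lactone methylene) joins the diene CH2 to C15' and the acetal carbon to C4' on the convex face anti to C6', and acid hydrolysis of the acetal and silyl enol ether gives the 1,3-dione; this sets spiro C4'.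

Step 10
Reactants: 18 acrolein; 19 methyl acrylate
Product: 20 methyl 3-hydroxy-2-methylidenepent-4-enoate
Conditions: DABCO (0.2 equiv), 19 (3 equiv, neat), slow addition of 18, rt
Reagents that add atoms: none
Why: Morita–Baylis–Hillman reaction with the acrylate in excess as donor and acrolein as the aldehyde; the carbinol centre is racemic and is removed in step 11.

Step 11
Reactants: 20 methyl 3-hydroxy-2-methylidenepent-4-enoate
Product: 21 methyl (2Z)-2-(bromomethyl)penta-2,4-dienoate
Conditions: PBr3 (0.4 equiv), Et2O, 0 °C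
Reagents that add atoms: phosphorus tribromide, BrP(Br)Br
Why: SN2' bromination of the Baylis–Hillman alcohol should give the conjugated (Z)-allylic bromide, and any regioisomeric pentadienyl bromide leads to the same allylindium species in step 12.

Step 12
Reactants: 21 methyl (2Z)-2-(bromomethyl)penta-2,4-dienoate; 22 (R)-2,2-dimethyl-1,3-dioxolane-4-carbaldehyde
Product: 24 cis vinyl α-methylene lactone acetonide, via hydroxy ester 23 (not isolated)
Conditions: In powder (1.2 equiv), THF/H2O (1:1), rt; then TsOH·H2O (0.1 equiv), CH2Cl2, rt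
Reagents that add atoms: none
Why: Aqueous Barbier allylation, in which the ester-chelated allylindium reacts at its γ-carbon through a chair transition state (C6/C7 syn) on the non-chelated face anti to the α-oxygen of the aldehyde (C5/C6 anti), and acid closes the syn adduct to the cis-lactone.

Step 13
Reactants: 24 cis vinyl α-methylene lactone acetonide
Product: 25 (2S,3R)-3-ethenyl-4-methylidene-5-oxooxolane-2-carbaldehyde
Conditions: H5IO6 (1.3 equiv), EtOAc, rt
Reagents that add atoms: none
Why: Periodic acid removes the terminal acetonide and cleaves the diol in one operation (Malaprade cleavage), which excises the glyceraldehyde stereocentre; the aldehyde is used at once to avoid epimerisation at C6.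

Step 14
Reactants: 25 (2S,3R)-3-ethenyl-4-methylidene-5-oxooxolane-2-carbaldehyde
Product: 26 (2E)-3-[(2R,3R)-3-ethenyl-4-methylidene-5-oxooxolan-2-yl]prop-2-enal
Conditions: Ph3P=CHCHO (1.1 equiv), CH2Cl2, rt
Reagents that add atoms: (triphenylphosphoranylidene)acetaldehyde, O=CC=P(c1ccccc1)(c1ccccc1)c1ccccc1
Why: Wittig olefination with the stabilised formyl ylide should give the (E)-enal under base-free conditions that leave C6 untouched.

Step 15
Reactants: 17 spiro triketone; 26 lactone enal
Product: 27 C1–C5 Michael adduct (handled as its cyclic hemiacetal)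
Conditions: (R)-α,α-diphenylprolinol trimethylsilyl ether (20 mol %), PhCO2H (20 mol %), CH2Cl2, 0 °C → rt
Reagents that add atoms: none
Why: Iminium-catalysed Michael addition of a cyclic 1,3-dione to an enal, in which C1 attacks C5 of the E-iminium ion on the face remote from the diphenyl(silyloxy)methyl group of the (R)-catalyst (C5 anti to the C6 oxygen), and lactol formation holds the adduct.

Step 16
Reactants: 27 C1–C5 Michael adduct
Product: 28 C10 alkenyl triflate aldehyde
Conditions: PhNTf2 (1.1 equiv), Et3N (1.5 equiv), DMAP (0.1 equiv), CH2Cl2, 0 °C → rt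
Reagents that add atoms: N-phenylbis(trifluoromethanesulfonimide), O=S(=O)(N(c1ccccc1)S(=O)(=O)C(F)(F)F)C(F)(F)F
Why: O-triflation of the ring-opened 1,3-dione enolate should occur at the oxygen on C10, remote from the quaternary spiro centre, and it is done before methylenation so that no free enol can add to the acrolein unit made next.

Step 17
Reactants: 28 C10 alkenyl triflate aldehyde
Product: 29 C10 triflate 2-substituted propenal (C4=C15)
Conditions: (CH2O)n (3 equiv), N-methylanilinium trifluoroacetate (1.2 equiv), THF, 60 °C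
Reagents that add atoms: formaldehyde (as paraformaldehyde), C=O
Why: Mannich–elimination α-methylenation of the aldehyde with a weakly nucleophilic anilinium salt, which neither displaces the triflate nor adds to the lactone methylenes.

Step 18
Reactants: 29 C10 triflate 2-substituted propenal
Product: 30 C10 triflate allylic alcohol
Conditions: NaBH4 (1 equiv), CeCl3·7H2O (1.2 equiv), MeOH/CH2Cl2, −78 °C; AcOH quench at −78 °C
Reagents that add atoms: none
Why: Luche 1,2-reduction, in which the enal reacts far faster at −78 °C than the hindered C2 and C3' ketones and cerium suppresses conjugate reduction.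

Step 19
Reactants: 30 C10 triflate allylic alcohol
Product: 31 coupling precursor (C10 triflate, C3 silyl ether, C7 vinyl)
Conditions: TBSOTf (1.1 equiv), 2,6-lutidine (2 equiv), CH2Cl2, −78 °C
Reagents that add atoms: tert-butyldimethylsilyl trifluoromethanesulfonate, CC(C)(C)[Si](C)(C)OS(=O)(=O)C(F)(F)F
Why: Silylation of the primary allylic alcohol under non-nucleophilic conditions blocks its addition–elimination onto the triflate-bearing C10 in the basic coupling step.

Step 20
Reactants: 31 coupling precursor
Product: 33 spiro cyclohexenone with closed cycloheptene, via alkylborane 32 (not isolated)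
Conditions: 9-BBN (1.3 equiv), THF, 0 °C → rt; then slow addition to Pd(dppf)Cl2 (10 mol %), AsPh3 (20 mol %), Cs2CO3 (3 equiv), DMF/THF/H2O, rt, 2 mM
Reagents that add atoms: none
Why: 9-BBN adds anti-Markovnikov to the monosubstituted C8=C9 alkene, which reacts far faster than the 1,1-disubstituted C4=C15 and C10'=C14' alkenes and the conjugated lactone methylenes, and places boron on C9; zerovalent palladium then inserts into the C10–O bond of the vinylogous acyl triflate, hydroxide-assisted transmetalation transfers the primary alkyl group and reductive elimination forms C9–C10. The closest known reaction is the intramolecular B-alkyl Suzuki–Miyaura coupling of alkenyl triflates, including triflates of cyclic 1,3-diones. The seven-membered ring (C1, C5, C6, C7, C8, C9, C10) closes by reductive elimination from an eight-membered palladacycle in an endo mode, C1=C10 becoming endocyclic, and no stereocentre is formed. The step needs hydroboration only at the vinyl group, which the bulk of 9-BBN secures, and coupling faster than β-hydride elimination or triflate hydrolysis, which the wide-bite-angle dppf ligand, AsPh3, high dilution and room temperature are chosen to secure. The triflate fixes the double bond at C1=C10, so no positional isomer of the tetrasubstituted alkene can form.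

Step 21
Reactants: 33 spiro cyclohexenone with closed cycloheptene
Product: 34 allylic bromide
Conditions: Ph3PBr2 (1.5 equiv), CH2Cl2, 0 °C → rt
Reagents that add atoms: triphenylphosphine dibromide, BrP(Br)(c1ccccc1)(c1ccccc1)c1ccccc1
Why: Triphenylphosphine dibromide converts a primary silyl ether directly into the bromide (silyl transfer to bromide, then SN2 on the alkoxyphosphonium ion).

Step 22
Reactants: 34 allylic bromide
Product: 35 C2 tertiary alcohol with closed cyclopentane (3-deoxo target)
Conditions: activated Zn dust (3 equiv), THF, 0 °C → rt, 5 mM; sat. aq NH4Cl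
Reagents that add atoms: none
Why: Intramolecular zinc Barbier allylation, in which the 2-substituted allylzinc (two equivalent CH2 termini) adds 1,2 to the C2 enone carbonyl in a five-membered closure and can reach only the face of C2 on which C4 lies, so the hydroxyl ends up cis to H5 as the target requires.

Step 23
Reactants: 35 C2 tertiary alcohol
Product: 36 2,3-diol
Conditions: SeO2 (0.5 equiv), t-BuOOH (3 equiv), CH2Cl2, 0 °C → rt
Reagents that add atoms: tert-butyl hydroperoxide, CC(C)(C)OO (oxygen relayed through selenium dioxide, O=[Se]=O)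
Why: Riley oxidation at the ring CH2 (C3) next to the exocyclic methylene of the cyclopentane, the same site type as in step 6, while the buried tetrasubstituted C1=C10 alkene is expected to react more slowly; the C3 configuration (expected cis to the C2 hydroxyl) is removed in step 24.

Step 24
Reactants: 36 2,3-diol
Product: 37 CNP0269880.1
Conditions: Dess–Martin periodinane (1.5 equiv), CH2Cl2, 0 °C → rt
Reagents that add atoms: none
Why: Dess–Martin oxidation converts the secondary allylic alcohol into the C3 enone, and the tertiary C2 alcohol cannot be oxidised.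

**Compound list**

1 | dehydrocostus lactone (guaia-4(15),10(14),11(13)-trien-12,6-olide, trans-lactone) | C=C1CC[C@H]2C(=C)CC[C@H]3C(=C)C(=O)O[C@@H]3[C@H]21 | starting material
2 | 13-(phenylsulfanyl)-11,13-dihydrodehydrocostus lactone (11S shown; the C11 epimer serves equally) | C=C1CC[C@H]2C(=C)CC[C@H]3[C@H](CSc4ccccc4)C(=O)O[C@@H]3[C@H]21 | intermediate
3 | 13-chloro-13-(phenylsulfanyl)-11,13-dihydrodehydrocostus lactone (C13 epimers) | C=C1CC[C@H]2C(=C)CC[C@H]3[C@H](C(Cl)Sc4ccccc4)C(=O)O[C@@H]3[C@H]21 | intermediate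
4 | 13-(phenylsulfanyl)dehydrocostus lactone, C11=C13H–SPh (alkene geometry not defined) | C=C1CC[C@H]2C(=C)CC[C@H]3C(=CSc4ccccc4)C(=O)O[C@@H]3[C@H]21 | intermediate
5 | 13-(phenylsulfonyl)dehydrocostus lactone, C11=C13H–SO2Ph | C=C1CC[C@H]2C(=C)CC[C@H]3C(=CS(=O)(=O)c4ccccc4)C(=O)O[C@@H]3[C@H]21 | intermediate
6 | 13-(phenylsulfonyl)guaia-4(15),7(11),10(14)-trien-12,6-olide (allyl sulfone butenolide) | C=C1CC[C@H]2C(=C)CCC3=C(CS(=O)(=O)c4ccccc4)C(=O)O[C@@H]3[C@H]21 | intermediate
7 | 13-oxoguaia-4(15),7(11),10(14)-trien-12,6-olide (3-formylbutenolide) | C=C1CC[C@H]2C(=C)CCC3=C(C=O)C(=O)O[C@@H]3[C@H]21 | intermediate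
8 | p-toluenesulfonylhydrazone of 7 | C=C1CC[C@H]2C(=C)CCC3=C(C=NNS(=O)(=O)c4ccc(C)cc4)C(=O)O[C@@H]3[C@H]21 | intermediate
9 | N'-(butenolid-3-ylmethyl) p-toluenesulfonohydrazide (C13H2–NH–NHTs) | C=C1CC[C@H]2C(=C)CCC3=C(CNNS(=O)(=O)c4ccc(C)cc4)C(=O)O[C@@H]3[C@H]21 | intermediate
10 | allylic diazene (C13H2–N=NH on the C7=C11 butenolide) | C=C1CC[C@H]2C(=C)CCC3=C(CN=N)C(=O)O[C@@H]3[C@H]21 | intermediate
11 | 7-epi-dehydrocostus lactone (cis-lactone) | C=C1CC[C@H]2C(=C)CC[C@@H]3C(=C)C(=O)O[C@@H]3[C@H]21 | intermediate
12 | 3α-hydroxy-7-epi-dehydrocostus lactone (the 3β epimer serves equally) | C=C1[C@H](O)C[C@H]2C(=C)CC[C@@H]3C(=C)C(=O)O[C@@H]3[C@H]21 | intermediate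
13 | 7-epi-dehydrozaluzanin C (3-oxo-7-epi-dehydrocostus lactone) | C=C1C(=O)C[C@H]2C(=C)CC[C@@H]3C(=C)C(=O)O[C@@H]3[C@H]21 | intermediate
14 | methyl 3-(trimethylsilyloxy)but-2-enoate | COC(=O)C=C(C)O[Si](C)(C)C | starting material
15 | 1-methoxy-1,3-bis(trimethylsilyloxy)buta-1,3-diene | COC(O[Si](C)(C)C)=CC(=C)O[Si](C)(C)C | intermediate
16 | spiro cycloadduct: C2 methyl trimethylsilyl acetal, C1=C10 silyl enol ether (C2 epimers) | COC1(O[Si](C)(C)C)C=C(O[Si](C)(C)C)CC[C@]12C(=O)C[C@H]3C(=C)CC[C@@H]4C(=C)C(=O)O[C@@H]4[C@H]32 | intermediate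
17 | spiro triketone: cyclohexane-1,3-dione (C2, C10) spiro-fused at C4' to the 3'-oxo-7'-epi-guaianolide (largely enolised) | O=C1CC(=O)[C@]2(CC1)C(=O)C[C@H]1C(=C)CC[C@@H]3C(=C)C(=O)O[C@@H]3[C@H]12 | intermediate
18 | acrolein | C=CC=O | starting material
19 | methyl acrylate | C=CC(=O)OC | starting material
20 | methyl 3-hydroxy-2-methylidenepent-4-enoate (racemic) | C=CC(O)C(=C)C(=O)OC | intermediate
21 | methyl (2Z)-2-(bromomethyl)penta-2,4-dienoate | C=C/C=C(\CBr)C(=O)OC | intermediate
22 | (R)-2,2-dimethyl-1,3-dioxolane-4-carbaldehyde | O=C[C@H]1COC(C)(C)O1 | starting material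
23 | methyl (3R,4S)-4-[(4R)-2,2-dimethyl-1,3-dioxolan-4-yl]-3-ethenyl-4-hydroxy-2-methylidenebutanoate | C=C[C@H](C(=C)C(=O)OC)[C@H](O)[C@H]1COC(C)(C)O1 | intermediate
24 | (4R,5S)-5-[(4R)-2,2-dimethyl-1,3-dioxolan-4-yl]-4-ethenyl-3-methylideneoxolan-2-one | C=C[C@@H]1C(=C)C(=O)O[C@@H]1[C@H]1COC(C)(C)O1 | intermediate
25 | (2S,3R)-3-ethenyl-4-methylidene-5-oxooxolane-2-carbaldehyde | C=C[C@@H]1C(=C)C(=O)O[C@@H]1C=O | intermediate
26 | (2E)-3-[(2R,3R)-3-ethenyl-4-methylidene-5-oxooxolan-2-yl]prop-2-enal | C=C[C@@H]1C(=C)C(=O)O[C@@H]1/C=C/C=O | intermediate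
27 | Michael adduct: 17 carrying at C1 the C5H(lactone)–CH2–CHO chain (drawn as enol aldehyde; exists as cyclic hemiacetal) | C=C[C@@H]1C(=C)C(=O)O[C@@H]1[C@@H](CC=O)C1=C(O)CC[C@@]2(C1=O)C(=O)C[C@H]3C(=C)CC[C@@H]4C(=C)C(=O)O[C@@H]4[C@H]32 | intermediate
28 | C10 alkenyl triflate of 27 with free C3 aldehyde | C=C[C@@H]1C(=C)C(=O)O[C@@H]1[C@@H](CC=O)C1=C(OS(=O)(=O)C(F)(F)F)CC[C@@]2(C1=O)C(=O)C[C@H]3C(=C)CC[C@@H]4C(=C)C(=O)O[C@@H]4[C@H]32 | intermediate
29 | C10 triflate with C4=C15 methylene and C3 aldehyde | C=C[C@@H]1C(=C)C(=O)O[C@@H]1[C@@H](C(=C)C=O)C1=C(OS(=O)(=O)C(F)(F)F)CC[C@@]2(C1=O)C(=O)C[C@H]3C(=C)CC[C@@H]4C(=C)C(=O)O[C@@H]4[C@H]32 | intermediate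
30 | C10 triflate with C3 allylic alcohol | C=C[C@@H]1C(=C)C(=O)O[C@@H]1[C@@H](C(=C)CO)C1=C(OS(=O)(=O)C(F)(F)F)CC[C@@]2(C1=O)C(=O)C[C@H]3C(=C)CC[C@@H]4C(=C)C(=O)O[C@@H]4[C@H]32 | intermediate
31 | coupling precursor: vinylogous acyl triflate (C10), C3 tert-butyldimethylsilyl ether, C7 vinyl | C=C[C@@H]1C(=C)C(=O)O[C@@H]1[C@@H](C(=C)CO[Si](C)(C)C(C)(C)C)C1=C(OS(=O)(=O)C(F)(F)F)CC[C@@]2(C1=O)C(=O)C[C@H]3C(=C)CC[C@@H]4C(=C)C(=O)O[C@@H]4[C@H]32 | intermediate
32 | B-(C9-alkyl)-9-borabicyclo[3.3.1]nonane from 31 | B1(CC[C@@H]2C(=C)C(=O)O[C@@H]2[C@@H](C(=C)CO[Si](C)(C)C(C)(C)C)C2=C(OS(=O)(=O)C(F)(F)F)CC[C@@]3(C2=O)C(=O)C[C@H]4C(=C)CC[C@@H]5C(=C)C(=O)O[C@@H]5[C@H]43)C2CCCC1CCC2 | intermediate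
33 | spiro cyclohexenone with closed cycloheptene (C2 ketone, C3 silyloxymethyl, C4=C15) | C=C(CO[Si](C)(C)C(C)(C)C)[C@H]1C2=C(CC[C@@H]3C(=C)C(=O)O[C@@H]31)CC[C@@]1(C2=O)C(=O)C[C@H]2C(=C)CC[C@@H]3C(=C)C(=O)O[C@@H]3[C@H]21 | intermediate
34 | allylic bromide (C3H2Br) | C=C(CBr)[C@H]1C2=C(CC[C@@H]3C(=C)C(=O)O[C@@H]31)CC[C@@]1(C2=O)C(=O)C[C@H]2C(=C)CC[C@@H]3C(=C)C(=O)O[C@@H]3[C@H]21 | intermediate
35 | 3-deoxo target: C2 tertiary alcohol, C3H2, all rings closed | C=C1C[C@]2(O)C3=C(CC[C@@H]4C(=C)C(=O)O[C@@H]4[C@@H]13)CC[C@]21C(=O)C[C@H]2C(=C)CC[C@@H]3C(=C)C(=O)O[C@@H]3[C@H]21 | intermediate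
36 | 2,3-diol (C3 hydroxyl drawn cis to the C2 hydroxyl; the C3 epimer serves equally) | C=C1[C@H](O)[C@]2(O)C3=C(CC[C@@H]4C(=C)C(=O)O[C@@H]4[C@@H]13)CC[C@]21C(=O)C[C@H]2C(=C)CC[C@@H]3C(=C)C(=O)O[C@@H]3[C@H]21 | intermediate
37 | CNP0269880.1 | C=C1C(=O)[C@]2(O)C3=C(CC[C@@H]4C(=C)C(=O)O[C@@H]4[C@@H]13)CC[C@]21C(=O)C[C@H]2C(=C)CC[C@@H]3C(=C)C(=O)O[C@@H]3[C@H]21 | target

**Step count and risks**

Total: 24 steps. Longest linear sequence: 18 steps (steps 1–7, 9, 15–24).

Steps most likely to fail:

1. Step 20. Three processes could defeat it: the borane may reduce the C2 enone or the C3' ketone; aqueous base may hydrolyse the vinylogous acyl triflate; protodeboronation or β-hydride elimination may outrun a slow seven-membered closure. The fallback sets out from 31 and comes back at 33. Hydroboration with diethylborane (from BH3·SMe2 and BEt3) should give the diethyl(alkyl)borane F1. Boron–zinc exchange with Et2Zn should give the alkyl(ethyl)zinc F2. Intramolecular Negishi coupling with Pd(dba)2 and tri(2-furyl)phosphine in THF/NMP then forms the same C9–C10 bond without any base, so the triflate never meets hydroxide.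

2. Step 23. The allylic oxidation may go to the wrong site: the doubly allylic C5–H, or the CH2 groups flanking the tetrasubstituted C1=C10 and the primed C10'=C14' alkenes. The fallback sets out from 33, bypasses steps 21–23 and comes back at 36 (or its C3 epimer, which serves equally). HF·pyridine should free the allylic alcohol F3, and MnO2 should give the 2-substituted propenal F4. CrCl2 with Me3SiCl in THF converts the enal into a γ-silyloxyallylchromium species that adds through C3 to the C2 ketone on the face fixed by the tether (pinacol-type cross-coupling), giving the C3 trimethylsilyl ether F5. Dilute acid hydrolyses F5 to the diol. C3 thus arrives already oxygenated and no late allylic oxidation is needed.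

3. Step 5. Hydrogen may be delivered to the wrong face of C7, which would return the trans-lactone, or the doubly activated butenolide may undergo conjugate reduction in place of 1,2-reduction of the hydrazone. The fallback sets out from 7 and comes back at 11. Luche reduction (NaBH4, CeCl3·7H2O, −78 °C) should give the 13-hydroxy butenolide F6, and CBr4/PPh3 the allylic bromide F7. Zinc dust in THF/aq NH4Cl then forms the allylzinc, which is protonated at its γ-carbon C7 on the open face syn to H6; this replaces the pericyclic hydrogen transfer by a polar protonation.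

Further compounds
F1 | step 20 | diethyl(C9-alkyl)borane from 31 | CCB(CC)CC[C@@H]1C(=C)C(=O)O[C@@H]1[C@@H](C(=C)CO[Si](C)(C)C(C)(C)C)C1=C(OS(=O)(=O)C(F)(F)F)CC[C@@]2(C1=O)C(=O)C[C@H]3C(=C)CC[C@@H]4C(=C)C(=O)O[C@@H]4[C@H]32
F2 | step 20 | ethyl(C9-alkyl)zinc from 31 | CC[Zn]CC[C@@H]1C(=C)C(=O)O[C@@H]1[C@@H](C(=C)CO[Si](C)(C)C(C)(C)C)C1=C(OS(=O)(=O)C(F)(F)F)CC[C@@]2(C1=O)C(=O)C[C@H]3C(=C)CC[C@@H]4C(=C)C(=O)O[C@@H]4[C@H]32
F3 | step 23 | C3 allylic alcohol of 33 | C=C(CO)[C@H]1C2=C(CC[C@@H]3C(=C)C(=O)O[C@@H]31)CC[C@@]1(C2=O)C(=O)C[C@H]2C(=C)CC[C@@H]3C(=C)C(=O)O[C@@H]3[C@H]21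
F4 | step 23 | C3 aldehyde (2-substituted propenal) of 33 | C=C(C=O)[C@H]1C2=C(CC[C@@H]3C(=C)C(=O)O[C@@H]31)CC[C@@]1(C2=O)C(=O)C[C@H]2C(=C)CC[C@@H]3C(=C)C(=O)O[C@@H]3[C@H]21
F5 | step 23 | C3 trimethylsilyl ether of diol 36 | C=C1[C@H](O[Si](C)(C)C)[C@]2(O)C3=C(CC[C@@H]4C(=C)C(=O)O[C@@H]4[C@@H]13)CC[C@]21C(=O)C[C@H]2C(=C)CC[C@@H]3C(=C)C(=O)O[C@@H]3[C@H]21
F6 | step 5 | 13-hydroxyguaia-4(15),7(11),10(14)-trien-12,6-olide | C=C1CC[C@H]2C(=C)CCC3=C(CO)C(=O)O[C@@H]3[C@H]21
F7 | step 5 | 13-bromoguaia-4(15),7(11),10(14)-trien-12,6-olide | C=C1CC[C@H]2C(=C)CCC3=C(CBr)C(=O)O[C@@H]3[C@H]21
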